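## Analysis of the target

The target is a B-type proanthocyanidin trimer, epiafzelechin-(4β→8)-epicatechin-(4β→8)-epicatechin: three 2-arylchroman-3-ol units joined by two C4→C8 bonds. The top unit has a 4-hydroxyphenyl ring B, the middle and lower units a 3,4-dihydroxyphenyl ring B, and every ring A is a phloroglucinol-type ring. There are eight stereocentres: C2 and C3 of each unit are R,R (aryl and hydroxyl cis), and C4 of the top and middle units carries its aryl bond trans to the C3 hydroxyl (by the CIP rules 4R in the top unit, 4S in the middle unit). The eleven phenols make the free compound sensitive to air and base (quinone methides, C2 epimerisation by ring opening), and the two C4–aryl bonds are cleaved by acid, so the phenols must stay masked until a final neutral step. The difficulties are the 2,3-cis relation, which is the less stable one and cannot be reached by equilibration, the two C4 centres, and the choice of C8 over C6 on each nucleophilic ring A. The strategy rests on one feature: C4 of the top unit is bonded to C4a of its own ring A and to C8 of ring A of the middle unit. Before O1–C2 of the top unit exists, these two rings are the same 2-hydroxy-4,6-dioxygenated aryl group, so C4 is a prochiral carbon bearing two identical phenols next to C3.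

## Retrosynthetic reasoning

33 ← 32 ← 31. The last two steps only unmask. The eleven benzyl ethers of 32 fall in one hydrogenolysis. The ring B sulfonate of 31, which hydrogenolysis would not remove, is cleaved one step earlier, while every other phenol is still an ether, so that no strong base meets a free polyphenol.

31 ← 28 + 30. The bond C4(middle)–C8(lower) is cut last. The lower unit is then simply the benzyl ether 30 of natural 29. C4 of the middle unit is set on a closed ring C, where a C4 cation is captured trans to the C3 oxygen. Making this bond before ring C of the middle unit is closed would leave C4 to an open-chain addition with no ring to direct it. The forward step must ionise the 4-alkoxy group of 28 without cleaving the C4–aryl bond already present.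

28 ← 27. The leaving group at C4 comes from C–H oxidation of the ring C methylene group of 27, the position ortho and para to three ring oxygens.

27 ← 25 (through 26). O1–C2 of the middle unit is cut as a reductive etherification of a phenol ketone. The cut is made here because hydride delivery to the cyclic oxocarbenium ion anti to the C3 oxygen gives the 2,3-cis relation directly. It is placed before C4 is substituted, so that no C4 aryl group blocks the face the hydride needs.

25 ← 22 + 23; 22 ← 21 ← 20. Ring B of the middle unit enters as the aryl-magnesium reagent 24 made from 23. The acyl partner is the Weinreb amide 22, so that addition stops at the ketone. 22 comes from lactone 21, the oxidation product of lactol 20.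

20 ← 17 + 18 (through 19). C3–C4 of the middle unit is cut as the addition of an enamine of 18 to quinone methide 19. This brings in C2 and C3 with the C3 oxygen, and a chiral secondary-amine catalyst sets C3. The methide carbon is unsubstituted, so no second centre is at stake.

17 ← 16 ← 15. The one-carbon unit that becomes C4 of the middle unit is placed ortho to the phenol left over from the key step. That phenol has only one free ortho position, the future C4a.

15 ← 14. This is the key disconnection: O1–C2 of the top unit. In the forward direction one of the two identical phenols of 14 opens the cis-epoxide at its benzylic carbon with inversion. This closes ring C, gives the 2,3-cis relation and turns the prochiral carbon into C4. The phenol that is not used is already the ring A of the middle unit, attached through its C8.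

14 ← 13 ← 12 ← 11. The epoxide comes from a Z-alkene by one catalytic asymmetric epoxidation, the only external source of chirality for the top unit. The Z-alkene comes from an alkyne by semihydrogenation. The phenols are acetates while palladium and oxidant are present.

11 ← 8 + 10; 8 ← 6 (through 7) ← 5; 10 ← 9. Ring B is attached by Sonogashira coupling of the aryl iodide 10, a sulfonate that deactivates the future C2 towards ionisation. The terminal alkyne comes from the masked aldehyde 6 by one-carbon homologation.

5 ← 1 + 2 (through 3 and 4). The bis(aryl)methine is cut into two molecules of 1 and the aldehyde carbon of 2. The ester of 2 ties up one phenol as a lactone and is the handle for the next carbon.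

## Alternatives that were turned down

Alternative 1: Ring C of the top unit is cut at C4–C4a and O1–C2. Phenol 1 would be joined to an aryl enone whose β-carbon is already bonded to C8 of a preformed benzyl-protected lower dimer. A chiral Brønsted acid would promote conjugate addition of the ortho carbon of 1 and cyclodehydration to the 4-aryl-4H-chromene A1.
- For it: both lower units come from the natural flavanol, so five of the eight stereocentres are bought, and the carbon skeleton of the top unit is complete in one step. On convergence and step economy it is stronger than the chosen route.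
- Against it: the β-carbon carries an aryl group with two ortho oxygens, so the addition is hindered and the catalyst must override a large chiral substrate. Phenol 1 can also react para to its hydroxyl.
- The relay from C4 to C3 and C2 is the main problem. Reagents that add to the C2=C3 enol ether from the face away from the C4 aryl group (hydroboration, hydrogenation) put hydrogen on C2 on that face and give the 2,4-cis series. The target is 2,4-trans, so oxygen would have to enter at C3 from the far face and hydride at C2 from the near face, through a labile 2-aryl enol-ether epoxide.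
- In its place the chosen route fixes C2, C3 and C4 of the top unit from one epoxide, obtains 2,3-cis directly by inversion, and puts its uncertain step early, on a small symmetrical substrate.

Alternative 2: Ring C of the top unit is cut at C4–C4a. A 3,5-bis(benzyloxy)phenyl ether on C2 would close onto a trans C3–C4 epoxide whose C4 already carries C8 of the benzylated dimer. A carbophilic or oxophilic Lewis acid would open the epoxide at C4, and the ortho carbon of the ether would attack to give the protected trimer A2.
- For it: A2 is one hydrogenolysis from the target, the lower dimer is from the chiral pool, and the two ortho positions of the ether are equivalent, so there is no regiochemical question. It is shorter after its key step than the chosen route.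
- Against it: the epoxide carbon C4 is benzylic to a 1,3,5-trioxygenated ring. Such an epoxide ionises very easily, so it is hard to make and purify, and its opening is SN1. C4 is then set by the face of a planar cation, not by the epoxide, and hydride or aryl shifts compete.
- The C2 aryl ether is also a benzylic ether of a 4-alkoxyphenyl group and is labile to the same Lewis acids. The precursor needs an enantioselective synthesis of three contiguous centres on the dimer.
- In the chosen route the epoxide carbons bear a sulfonate-deactivated aryl group and an sp3 carbon, so the epoxide can be isolated and opened with inversion. C4 is decided by a steric choice between two closed transition states, not by a free cation.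

Alternative 3: Ring C of the top unit is cut at C3–C4 and O1–C2 (as a lactol). A phenol carrying a benzhydrol carbon bonded to C8 of the benzylated dimer would lose water to a quinone methide. The enamine of 18 with a diarylprolinol silyl ether would add at C4, and the phenol would close on the aldehyde to the 3,4-trans lactol A3.
- For it: the reaction type is established and is used in the chosen route (step 12) in its simplest form, and the lower dimer again comes from the chiral pool. On convergence it is stronger.
- Against it: the methide carbon carries an aryl group with two ortho oxygens and the whole dimer. It is strongly stabilised and shielded, so addition is slow and reversible, and C4 must be set in an open-chain addition against the bias of the substrate.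
- A3 still lacks ring B. C2 has to be turned into an aryl ketone and reduced past an axial C4 aryl group, since direct aryl addition to a C2 oxocarbenium ion would come trans to the C3 oxygen and give 2,3-trans. That is four to five more steps.
- The chosen route uses the quinone methide reaction only where the methide carbon is unsubstituted. Each C4 is set either by the epoxide opening or by capture of a ring-bound cation.

Key step: step 9

Assumption: compounds 18 and 23 and both chiral catalysts are purchased; the sense of induction of each catalyst is taken from its usual model and would be confirmed on the first intermediate.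

Naming remark: TU stands for the top-unit group (2R,3R)-5,7-bis(benzyloxy)-3-hydroxy-2-[4-(methanesulfonyloxy)phenyl]chroman-4-yl, bonded through C4 with the bond β (trans to the C3 hydroxyl and to the C2 aryl group). The CIP descriptor of that C4 changes with the priority of the attached ring, but its geometry does not.

## Route

Step 1
Reactants: 1 3,5-bis(benzyloxy)phenol (2 equiv); 2 ethyl glyoxylate
Product: 5 4,6-bis(benzyloxy)-3-[2,4-bis(benzyloxy)-6-hydroxyphenyl]benzofuran-2(3H)-one (racemic), via mandelate ester 3 (not isolated), via diarylacetate 4 (not isolated)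
Conditions: EtMgBr (2 equiv), Et2O, 0 °C; toluene, 2, 20 → 90 °C; aq. NH4Cl; p-TsOH (cat.), toluene, 60 °C
Reagents that add atoms: none
Why: Magnesium phenoxide-directed ortho-hydroxyalkylation (a templated Friedel–Crafts reaction): the aldehyde bound to the phenoxide magnesium is delivered to the ortho carbon, which avoids the para position between the two benzyloxy groups, and the benzylic magnesium alkoxide of 3 is then replaced by the ortho carbon of a second phenoxide through a chelated quinone methide. Acid closes the ester of 4 onto one phenol; C3 of the lactone is stereogenic but racemic, which does not matter because it becomes a prochiral carbon again in 7.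

Step 2
Reactants: 5 benzofuranone
Product: 6 4,6-bis(benzyloxy)-3-[2,4-bis(benzyloxy)-6-hydroxyphenyl]-2,3-dihydrobenzofuran-2-ol (lactol, mixture of stereoisomers)
Conditions: DIBAL-H (i-Bu2AlH, 2.2 equiv), CH2Cl2, −78 °C; Rochelle salt
Reagents that add atoms: none
Why: Partial reduction of a lactone to the lactol with DIBAL-H; the aluminium hemiacetal is stable at −78 °C, and one extra equivalent is consumed by the free phenol.

Step 3
Reactants: 6 lactol
Product: 8 (prop-2-yne-1,1-diyl)bis[3,5-bis(benzyloxy)-2,1-phenylene] diacetate, via alkyne bisphenol 7 (not isolated)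
Conditions: dimethyl (1-diazo-2-oxopropyl)phosphonate, K2CO3, MeOH–THF, 0 °C → rt; evaporate; Ac2O, pyridine, DMAP (cat.), CH2Cl2, 0 °C → rt
Reagents that add atoms: dimethyl (1-diazo-2-oxopropyl)phosphonate, COP(=O)(OC)C(=[N+]=[N-])C(C)=O; acetic anhydride, CC(=O)OC(C)=O
Why: Ohira–Bestmann homologation: in methanolic K2CO3 the lactol is in equilibrium with the aryloxide aldehyde, which the diazophosphonate anion converts into the terminal alkyne; the α-carbon is not stereogenic, so enolisation is harmless. Acetylation then masks both phenols for the palladium, hydrogenation and oxidation steps and makes the two aryl groups identical.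

Step 4
Reactants: 9 4-iodophenol
Product: 10 4-iodophenyl methanesulfonate
Conditions: MsCl, Et3N, CH2Cl2, 0 °C
Reagents that add atoms: methanesulfonyl chloride, CS(Cl)(=O)=O
Why: Sulfonylation of a phenol; the mesylate is an electron-withdrawing, acid-stable mask of the ring B hydroxyl.

Step 5
Reactants: 8 alkyne diacetate; 10 4-iodophenyl methanesulfonate
Product: 11 {3-[4-(methanesulfonyloxy)phenyl]prop-2-yne-1,1-diyl}bis[3,5-bis(benzyloxy)-2,1-phenylene] diacetate
Conditions: Pd(PPh3)2Cl2 (3 mol %), CuI (5 mol %), Et3N, THF, rt, degassed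
Reagents that add atoms: none
Why: Sonogashira coupling of a terminal alkyne with an aryl iodide; the iodide reacts at room temperature while the aryl mesylate is inert to zerovalent palladium under these conditions.

Step 6
Reactants: 11 internal alkyne
Product: 12 (Z)-{3-[4-(methanesulfonyloxy)phenyl]prop-2-ene-1,1-diyl}bis[3,5-bis(benzyloxy)-2,1-phenylene] diacetate
Conditions: H2 (1 atm), Pd/CaCO3 poisoned with Pb(OAc)2, quinoline, EtOAc, rt
Reagents that add atoms: none
Why: Lindlar semihydrogenation: syn delivery of hydrogen on the poisoned surface gives the Z-alkene, and benzyl ethers, aryl acetates and the mesylate are not touched.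

Step 7
Reactants: 12 Z-alkene
Product: 13 (2R,3S)-2-{bis[2-acetoxy-4,6-bis(benzyloxy)phenyl]methyl}-3-[4-(methanesulfonyloxy)phenyl]oxirane (cis)
Conditions: (S,S)-(salen)MnCl [salen = N,N′-bis(3,5-di-tert-butylsalicylidene)cyclohexane-1,2-diamine; 5 mol %], mCPBA, NMO, CH2Cl2, −78 °C
Reagents that add atoms: mCPBA, OOC(=O)c1cccc(Cl)c1
Why: Jacobsen–Katsuki epoxidation of a cis-disubstituted aryl alkene, the best substrate class for (salen)MnCl (a chloride complex of trivalent manganese); by analogy with cis-β-methylstyrene the (S,S)-catalyst should add oxygen to the face that makes the benzylic carbon S and the other carbon R, which sets both epoxide centres at once. Low temperature and the electron-poor aryl group disfavour the stepwise radical pathway that would give trans-epoxide, and the peracid/N-oxide oxidant avoids hypochlorite, which would chlorinate the electron-rich rings.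

Step 8
Reactants: 13 epoxide diacetate
Product: 14 (2R,3S)-2-{bis[2,4-bis(benzyloxy)-6-hydroxyphenyl]methyl}-3-[4-(methanesulfonyloxy)phenyl]oxirane (cis)
Conditions: NH4OAc, MeOH–THF–H2O, rt
Reagents that add atoms: none
Why: Near-neutral methanolysis of aryl acetates with ammonium acetate; a carbonate or alkoxide base is avoided because a phenoxide would open the epoxide in the 5-exo mode at the non-benzylic carbon. The bisphenol is used at once.

Step 9
Reactants: 14 epoxide bisphenol
Product: 15 (2R,3R,4S)-5,7-bis(benzyloxy)-4-[2,4-bis(benzyloxy)-6-hydroxyphenyl]-2-[4-(methanesulfonyloxy)phenyl]chroman-3-ol (2,3-cis, 3,4-trans)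
Conditions: camphorsulfonic acid (10 mol %), CH2Cl2, −40 → 0 °C
Reagents that add atoms: none
Why: The acid activates the epoxide oxygen and one of the two ortho-phenol oxygens attacks the benzylic carbon (the future C2) from the side opposite to the breaking C–O bond, so that O1–C2 forms with inversion while C3 keeps its oxygen and its configuration; the closest known reaction type is the acid-promoted cyclisation of 2-hydroxybenzyl-substituted aryl epoxides to flavan-3-ols, and what has not been tested is the competition between two phenols. Ring C of the top unit closes in the 6-endo mode; the 5-exo alternative (attack at C3 to a dihydrobenzofuran) is disfavoured because C3 is flanked by the diarylmethyl group and has no benzylic activation. C2 is set by inversion of the S-configured epoxide carbon and C3 is carried over from the epoxide, which together give the 2,3-cis (2R,3R) arrangement from the cis-epoxide. C4 is set by which phenol attacks: backside attack fixes the half-chair of the closing ring with ring B on the pseudoaxial side of C2 (a consequence of the cis-epoxide), and whichever substituent of C4 shares that face meets ring B in a syn-pentane (1,3-diaxial) contact. The transition state in which hydrogen takes that position and the spectator aryl group points outwards, pseudoequatorial and trans to the C3–O bond, should therefore be preferred, and it leads to the 3,4-trans product; after closure the half-chair inverts, ring B becomes equatorial and the C4 aryl group pseudoaxial, which removes its peri contact with the 5-benzyloxy group. The step needs three selectivities: 6-endo over 5-exo (benzylic C2), inversion over ionisation (the sulfonate on ring B destabilises a C2 cation, and a non-polar solvent at low temperature keeps the opening SN2-like), and group selection (the syn-pentane argument, which works against a smaller peri strain in the favoured transition state and is the least secure of the three).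

Step 10
Reactants: 15 flavan phenol
Product: 16 4,6-bis(benzyloxy)-2-hydroxy-3-(TU)benzaldehyde
Conditions: MgCl2, Et3N, (CH2O)n, THF, reflux
Reagents that add atoms: paraformaldehyde (formaldehyde), C=O
Why: Casnati–Skattebøl ortho-formylation: the magnesium phenoxide delivers formaldehyde to its only free ortho position (the future C4a of the middle unit), and a second formaldehyde oxidises the magnesium salicyl alkoxide to the aldehyde; the position between the two benzyloxy groups and ring A of the top unit, which has no free phenol, are not reached.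

Step 11
Reactants: 16 salicylaldehyde
Product: 17 3,5-bis(benzyloxy)-2-(hydroxymethyl)-6-(TU)phenol
Conditions: NaBH4, THF–MeOH, 0 °C
Reagents that add atoms: none
Why: Hydride reduction of an aldehyde; the electron-rich salicyl alcohol is kept free of acid and used directly.

Step 12
Reactants: 17 salicyl alcohol; 18 benzyloxyacetaldehyde (3 equiv)
Product: 20 (3R)-3,5,7-tris(benzyloxy)-8-(TU)chroman-2-ol (lactol, both anomers), via quinone methide 19 (not isolated)
Conditions: (S)-α,α-diphenylprolinol trimethylsilyl ether (20 mol %), PhCO2H (20 mol %), toluene, rt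
Reagents that add atoms: none
Why: Aminocatalytic α-alkylation of an aldehyde by an ortho-quinone methide: the weak acid promotes loss of water from the trioxygenated salicyl alcohol to 19, the enamine of 18 adds to its unsubstituted methylene carbon, and after hydrolysis the phenol closes on the aldehyde. C3 is set by the catalyst, whose diphenyl(silyloxy)methyl group shields one face of the E-enamine; with the (S)-catalyst the usual model predicts the 3R product. No other lasting stereocentre is formed, and the top unit is too remote to interfere.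

Step 13
Reactants: 20 lactol
Product: 21 (3R)-3,5,7-tris(benzyloxy)-8-(TU)chroman-2-one
Conditions: Ag2CO3 on Celite, toluene, 80 °C
Reagents that add atoms: none
Why: Fétizon oxidation: Ag2CO3 on Celite oxidises lactols much faster than secondary alcohols, so the C3 hydroxyl of the top unit survives, and the neutral medium does not epimerise C3.

Step 14
Reactants: 21 lactone
Product: 22 (2R)-2-(benzyloxy)-3-[4,6-bis(benzyloxy)-2-hydroxy-3-(TU)phenyl]-N-methoxy-N-methylpropanamide
Conditions: MeNH(OMe)·HCl, AlMe3, CH2Cl2, 0 °C → rt
Reagents that add atoms: N,O-dimethylhydroxylamine hydrochloride, CNOC.Cl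
Why: Weinreb aminolysis of an aryl ester (lactone) by the aluminium amide formed from AlMe3 and the hydroxylamine salt; the reagent is not basic enough to touch the mesylate or the α-stereocentre.

Step 15
Reactants: 22 Weinreb amide; 23 4-bromo-1,2-bis(benzyloxy)benzene
Product: 25 (2R)-2-(benzyloxy)-1-[3,4-bis(benzyloxy)phenyl]-3-[4,6-bis(benzyloxy)-2-hydroxy-3-(TU)phenyl]propan-1-one, via aryl Grignard reagent 24 (not isolated)
Conditions: 23, Mg, THF, rt; then 22 (0.33 equiv), THF, −40 → 0 °C; aq. NH4Cl
Reagents that add atoms: none
Why: Weinreb ketone synthesis: the aryl Grignard reagent adds once because the magnesium chelate of the tetrahedral adduct survives until work-up; two further equivalents are consumed by the phenol and the C3 hydroxyl of the top unit, and an aryl mesylate is inert to an aryl Grignard reagent at this temperature without a nickel or iron catalyst.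

Step 16
Reactants: 25 phenol ketone
Product: 27 (2R,3R)-3,5,7-tris(benzyloxy)-2-[3,4-bis(benzyloxy)phenyl]-8-(TU)chroman (2,3-cis), via cyclic hemiketal 26 (not isolated)
Conditions: Et3SiH, BF3·OEt2, CH2Cl2, −78 → −30 °C
Reagents that add atoms: none
Why: Reductive etherification: BF3·OEt2 closes the phenol onto the ketone (hemiketal 26) and ionises it to the 2-aryl oxocarbenium ion, which Et3SiH reduces. Hydride enters C2 anti to the pseudoaxial C3 benzyloxy group, so that ring B ends cis to it (2R); this is the known course for 2,3-cis flavans made from such hydroxy ketones, and C4 is still CH2, so nothing shields that face.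

Step 17
Reactants: 27 dimer flavan
Product: 28 (2R,3R,4S)-3,5,7-tris(benzyloxy)-2-[3,4-bis(benzyloxy)phenyl]-4-(2-ethoxyethoxy)-8-(TU)chroman (4β-alkoxy, 3,4-trans)
Conditions: DDQ, 2-ethoxyethanol, CH2Cl2, rt
Reagents that add atoms: 2-ethoxyethanol, CCOCCO
Why: Benzylic C–H oxidation by DDQ (hydride abstraction) at C4 of the middle unit, which is ortho and para to three ring oxygens and offers a pseudoaxial C–H bond aligned with the π system of ring A; the cation is trapped by the alcohol trans to the C3 benzyloxy group. The tertiary C4–H of the top unit should not compete: it is pseudoequatorial and lies close to the plane of both flanking rings, so it overlaps poorly with either π system, and its cation would force the pendant ring out of conjugation.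

Step 18
Reactants: 29 (−)-epicatechin
Product: 30 5,7,3′,4′-tetra-O-benzyl-(−)-epicatechin
Conditions: BnBr, K2CO3, DMF, rt
Reagents that add atoms: benzyl bromide, BrCc1ccccc1
Why: Williamson etherification; K2CO3 deprotonates only the four phenols, so the C3 hydroxyl stays free.

Step 19
Reactants: 28 4-alkoxy dimer; 30 tetra-O-benzylepicatechin (4 equiv)
Product: 31 protected trimer: 28 in which the 2-ethoxyethoxy group is replaced by C8 of 30 (4β→8 bond, 3,4-trans in the middle unit); top unit 4′-OMs and 3-OH, middle unit 3-OBn, lower unit 3-OH, all other phenols benzylated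
Conditions: TMSOTf, CH2Cl2, −78 → −40 °C; Et3N quench
Reagents that add atoms: none
Why: Lewis acid-mediated flavan coupling (Friedel–Crafts alkylation): TMSOTf ionises the 4-alkoxy group and the C4 cation is attacked by C8 of 30 from the face trans to the C3 benzyloxy group, which sets C4 of the middle unit as in established procyanidin couplings. An excess of 30 suppresses self-condensation of 28, and the low temperature spares the C4–aryl bond already present.

Step 20
Reactants: 31 protected trimer mesylate
Product: 32 protected trimer with free 4′-hydroxyl on ring B of the top unit (eleven benzyl ethers)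
Conditions: LDA (LiN(i-Pr)2, excess), THF, −78 → 0 °C; aq. NH4Cl
Reagents that add atoms: none
Why: Cleavage of an aryl mesylate with a lithium amide: deprotonation of the S-methyl group expels the phenoxide (E1cB, sulfene); benzyl ethers and the stereocentres are inert at this temperature, and the base meets no free polyphenol.

Step 21
Reactants: 32 benzylated trimer
Product: 33 epiafzelechin-(4β→8)-epicatechin-(4β→8)-epicatechin (top unit 2R,3R,4R; middle unit 2R,3R,4S; lower unit 2R,3R)
Conditions: H2 (1 atm), Pd(OH)2/C, THF–MeOH–H2O, rt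
Reagents that add atoms: none
Why: Hydrogenolysis of the eleven benzyl ethers over Pd(OH)2/C under neutral conditions; no acid or base is present that could cleave the C4–aryl bonds or epimerise C2.

## Compound list

1 | 3,5-bis(benzyloxy)phenol | Oc1cc(OCc2ccccc2)cc(OCc2ccccc2)c1 | starting material
2 | ethyl glyoxylate | CCOC(=O)C=O | starting material
3 | ethyl 2-[2,4-bis(benzyloxy)-6-hydroxyphenyl]-2-hydroxyacetate (racemic) | CCOC(=O)C(O)c1c(O)cc(OCc2ccccc2)cc1OCc1ccccc1 | intermediate (not isolated)
4 | ethyl 2,2-bis[2,4-bis(benzyloxy)-6-hydroxyphenyl]acetate | CCOC(=O)C(c1c(O)cc(OCc2ccccc2)cc1OCc1ccccc1)c1c(O)cc(OCc2ccccc2)cc1OCc1ccccc1 | intermediate (not isolated)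
5 | 4,6-bis(benzyloxy)-3-[2,4-bis(benzyloxy)-6-hydroxyphenyl]benzofuran-2(3H)-one (racemic) | O=C1Oc2cc(OCc3ccccc3)cc(OCc3ccccc3)c2C1c1c(O)cc(OCc2ccccc2)cc1OCc1ccccc1 | intermediate
6 | 4,6-bis(benzyloxy)-3-[2,4-bis(benzyloxy)-6-hydroxyphenyl]-2,3-dihydrobenzofuran-2-ol (mixture of stereoisomers) | OC1Oc2cc(OCc3ccccc3)cc(OCc3ccccc3)c2C1c1c(O)cc(OCc2ccccc2)cc1OCc1ccccc1 | intermediate
7 | 2,2′-(prop-2-yne-1,1-diyl)bis[3,5-bis(benzyloxy)phenol] | C#CC(c1c(O)cc(OCc2ccccc2)cc1OCc1ccccc1)c1c(O)cc(OCc2ccccc2)cc1OCc1ccccc1 | intermediate (not isolated)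
8 | (prop-2-yne-1,1-diyl)bis[3,5-bis(benzyloxy)-2,1-phenylene] diacetate | C#CC(c1c(OC(C)=O)cc(OCc2ccccc2)cc1OCc1ccccc1)c1c(OC(C)=O)cc(OCc2ccccc2)cc1OCc1ccccc1 | intermediate
9 | 4-iodophenol | Oc1ccc(I)cc1 | starting material
10 | 4-iodophenyl methanesulfonate | CS(=O)(=O)Oc1ccc(I)cc1 | intermediate
11 | {3-[4-(methanesulfonyloxy)phenyl]prop-2-yne-1,1-diyl}bis[3,5-bis(benzyloxy)-2,1-phenylene] diacetate | CS(=O)(=O)Oc1ccc(cc1)C#CC(c1c(OC(C)=O)cc(OCc2ccccc2)cc1OCc1ccccc1)c1c(OC(C)=O)cc(OCc2ccccc2)cc1OCc1ccccc1 | intermediate
12 | (Z)-{3-[4-(methanesulfonyloxy)phenyl]prop-2-ene-1,1-diyl}bis[3,5-bis(benzyloxy)-2,1-phenylene] diacetate | CS(=O)(=O)Oc1ccc(cc1)/C=C\C(c1c(OC(C)=O)cc(OCc2ccccc2)cc1OCc1ccccc1)c1c(OC(C)=O)cc(OCc2ccccc2)cc1OCc1ccccc1 | intermediate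
13 | (2R,3S)-2-{bis[2-acetoxy-4,6-bis(benzyloxy)phenyl]methyl}-3-[4-(methanesulfonyloxy)phenyl]oxirane (cis) | CS(=O)(=O)Oc1ccc(cc1)[C@@H]1O[C@@H]1C(c1c(OC(C)=O)cc(OCc2ccccc2)cc1OCc1ccccc1)c1c(OC(C)=O)cc(OCc2ccccc2)cc1OCc1ccccc1 | intermediate
14 | (2R,3S)-2-{bis[2,4-bis(benzyloxy)-6-hydroxyphenyl]methyl}-3-[4-(methanesulfonyloxy)phenyl]oxirane (cis) | CS(=O)(=O)Oc1ccc(cc1)[C@@H]1O[C@@H]1C(c1c(O)cc(OCc2ccccc2)cc1OCc1ccccc1)c1c(O)cc(OCc2ccccc2)cc1OCc1ccccc1 | intermediate (key-step precursor)
15 | (2R,3R,4S)-5,7-bis(benzyloxy)-4-[2,4-bis(benzyloxy)-6-hydroxyphenyl]-2-[4-(methanesulfonyloxy)phenyl]chroman-3-ol (2,3-cis, 3,4-trans) | CS(=O)(=O)Oc1ccc([C@H]2Oc3cc(OCc4ccccc4)cc(OCc4ccccc4)c3[C@H](c3c(O)cc(OCc4ccccc4)cc3OCc3ccccc3)[C@H]2O)cc1 | intermediate (key-step product)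
16 | 4,6-bis(benzyloxy)-2-hydroxy-3-(TU)benzaldehyde | CS(=O)(=O)Oc1ccc([C@H]2Oc3cc(OCc4ccccc4)cc(OCc4ccccc4)c3[C@H](c3c(O)c(C=O)c(OCc4ccccc4)cc3OCc3ccccc3)[C@H]2O)cc1 | intermediate
17 | 3,5-bis(benzyloxy)-2-(hydroxymethyl)-6-(TU)phenol | CS(=O)(=O)Oc1ccc([C@H]2Oc3cc(OCc4ccccc4)cc(OCc4ccccc4)c3[C@H](c3c(O)c(CO)c(OCc4ccccc4)cc3OCc3ccccc3)[C@H]2O)cc1 | intermediate
18 | benzyloxyacetaldehyde | O=CCOCc1ccccc1 | starting material
19 | 3,5-bis(benzyloxy)-6-methylene-2-(TU)cyclohexa-2,4-dien-1-one (ortho-quinone methide) | CS(=O)(=O)Oc1ccc([C@H]2Oc3cc(OCc4ccccc4)cc(OCc4ccccc4)c3[C@H](C3=C(OCc4ccccc4)C=C(OCc4ccccc4)C(=C)C3=O)[C@H]2O)cc1 | intermediate (not isolated)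
20 | (3R)-3,5,7-tris(benzyloxy)-8-(TU)chroman-2-ol (both anomers) | CS(=O)(=O)Oc1ccc([C@H]2Oc3cc(OCc4ccccc4)cc(OCc4ccccc4)c3[C@H](c3c(OCc4ccccc4)cc(OCc4ccccc4)c4c3OC(O)[C@H](OCc3ccccc3)C4)[C@H]2O)cc1 | intermediate
21 | (3R)-3,5,7-tris(benzyloxy)-8-(TU)chroman-2-one | CS(=O)(=O)Oc1ccc([C@H]2Oc3cc(OCc4ccccc4)cc(OCc4ccccc4)c3[C@H](c3c(OCc4ccccc4)cc(OCc4ccccc4)c4c3OC(=O)[C@H](OCc3ccccc3)C4)[C@H]2O)cc1 | intermediate
22 | (2R)-2-(benzyloxy)-3-[4,6-bis(benzyloxy)-2-hydroxy-3-(TU)phenyl]-N-methoxy-N-methylpropanamide | CS(=O)(=O)Oc1ccc([C@H]2Oc3cc(OCc4ccccc4)cc(OCc4ccccc4)c3[C@H](c3c(O)c(C[C@@H](OCc4ccccc4)C(=O)N(C)OC)c(OCc4ccccc4)cc3OCc3ccccc3)[C@H]2O)cc1 | intermediate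
23 | 4-bromo-1,2-bis(benzyloxy)benzene | Brc1ccc(OCc2ccccc2)c(OCc2ccccc2)c1 | starting material
24 | [3,4-bis(benzyloxy)phenyl]magnesium bromide | Br[Mg]c1ccc(OCc2ccccc2)c(OCc2ccccc2)c1 | intermediate (not isolated)
25 | (2R)-2-(benzyloxy)-1-[3,4-bis(benzyloxy)phenyl]-3-[4,6-bis(benzyloxy)-2-hydroxy-3-(TU)phenyl]propan-1-one | CS(=O)(=O)Oc1ccc([C@H]2Oc3cc(OCc4ccccc4)cc(OCc4ccccc4)c3[C@H](c3c(O)c(C[C@@H](OCc4ccccc4)C(=O)c4ccc(OCc5ccccc5)c(OCc5ccccc5)c4)c(OCc4ccccc4)cc3OCc3ccccc3)[C@H]2O)cc1 | intermediate
26 | (3R)-3,5,7-tris(benzyloxy)-2-[3,4-bis(benzyloxy)phenyl]-8-(TU)chroman-2-ol (cyclic hemiketal) | CS(=O)(=O)Oc1ccc([C@H]2Oc3cc(OCc4ccccc4)cc(OCc4ccccc4)c3[C@H](c3c(OCc4ccccc4)cc(OCc4ccccc4)c4c3OC(O)(c3ccc(OCc5ccccc5)c(OCc5ccccc5)c3)[C@H](OCc3ccccc3)C4)[C@H]2O)cc1 | intermediate (not isolated)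
27 | (2R,3R)-3,5,7-tris(benzyloxy)-2-[3,4-bis(benzyloxy)phenyl]-8-(TU)chroman (2,3-cis) | CS(=O)(=O)Oc1ccc([C@H]2Oc3cc(OCc4ccccc4)cc(OCc4ccccc4)c3[C@H](c3c(OCc4ccccc4)cc(OCc4ccccc4)c4c3O[C@H](c3ccc(OCc5ccccc5)c(OCc5ccccc5)c3)[C@H](OCc3ccccc3)C4)[C@H]2O)cc1 | intermediate
28 | (2R,3R,4S)-3,5,7-tris(benzyloxy)-2-[3,4-bis(benzyloxy)phenyl]-4-(2-ethoxyethoxy)-8-(TU)chroman (4β-alkoxy, 3,4-trans) | CS(=O)(=O)Oc1ccc([C@H]2Oc3cc(OCc4ccccc4)cc(OCc4ccccc4)c3[C@H](c3c(OCc4ccccc4)cc(OCc4ccccc4)c4c3O[C@H](c3ccc(OCc5ccccc5)c(OCc5ccccc5)c3)[C@H](OCc3ccccc3)[C@H]4OCCOCC)[C@H]2O)cc1 | intermediate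
29 | (−)-epicatechin | O[C@@H]1Cc2c(O)cc(O)cc2O[C@@H]1c1ccc(O)c(O)c1 | starting material
30 | 5,7,3′,4′-tetra-O-benzyl-(−)-epicatechin | O[C@@H]1Cc2c(OCc3ccccc3)cc(OCc3ccccc3)cc2O[C@@H]1c1ccc(OCc2ccccc2)c(OCc2ccccc2)c1 | intermediate
31 | protected trimer (top unit 4′-OMs, 3-OH; middle unit 3-OBn; lower unit 3-OH; ten aryl benzyl ethers; both interflavan bonds 4β→8) | CS(=O)(=O)Oc1ccc([C@H]2Oc3cc(OCc4ccccc4)cc(OCc4ccccc4)c3[C@H](c3c(OCc4ccccc4)cc(OCc4ccccc4)c4c3O[C@H](c3ccc(OCc5ccccc5)c(OCc5ccccc5)c3)[C@H](OCc3ccccc3)[C@H]4c3c(OCc4ccccc4)cc(OCc4ccccc4)c4c3O[C@H](c3ccc(OCc5ccccc5)c(OCc5ccccc5)c3)[C@H](O)C4)[C@H]2O)cc1 | intermediate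
32 | protected trimer with free 4′-hydroxyl on ring B of the top unit | Oc1ccc([C@H]2Oc3cc(OCc4ccccc4)cc(OCc4ccccc4)c3[C@H](c3c(OCc4ccccc4)cc(OCc4ccccc4)c4c3O[C@H](c3ccc(OCc5ccccc5)c(OCc5ccccc5)c3)[C@H](OCc3ccccc3)[C@H]4c3c(OCc4ccccc4)cc(OCc4ccccc4)c4c3O[C@H](c3ccc(OCc5ccccc5)c(OCc5ccccc5)c3)[C@H](O)C4)[C@H]2O)cc1 | intermediate
33 | epiafzelechin-(4β→8)-epicatechin-(4β→8)-epicatechin | Oc1ccc([C@H]2Oc3cc(O)cc(O)c3[C@H](c3c(O)cc(O)c4c3O[C@H](c3ccc(O)c(O)c3)[C@H](O)[C@H]4c3c(O)cc(O)c4c3O[C@H](c3ccc(O)c(O)c3)[C@H](O)C4)[C@H]2O)cc1 | target

## Step count and least certain steps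

Total: 21 steps. Longest linear sequence: 19 steps (steps 1–3, 5–17 and 19–21).

**Step 9 (key step).** The selection between the two phenols may be too weak, so that both close and C4 is formed as a mixture; partial ionisation at the benzylic carbon would also erode the inversion and bring in the 2,3-trans series. The group selection rests on a syn-pentane contact that is opposed by peri strain in the favoured transition state. The fallback sets out from 14 and comes back at 15. The crude cyclisation mixture of 15 and its C4 epimer, (2R,3R,4R)-5,7-bis(benzyloxy)-4-[2,4-bis(benzyloxy)-6-hydroxyphenyl]-2-[4-(methanesulfonyloxy)phenyl]chroman-3-ol F1, is not separated. It is treated with benzyl mercaptan and trifluoroacetic acid in CH2Cl2. As in the thiolytic degradation of proanthocyanidins, ipso-protonation cleaves the C4–aryl bond, 1 is released, and both epimers converge on the 4β-benzylthio flavan, (2R,3S,4S)-4-(benzylthio)-5,7-bis(benzyloxy)-2-[4-(methanesulfonyloxy)phenyl]chroman-3-ol F2. F2 is then activated with AgBF4 in the presence of an excess of 1. The C4 cation of a 2,3-cis flavan is captured trans to the C3 hydroxyl, and the less hindered ortho carbon of 1 attacks, which returns 15; a para-linked regioisomer would be removed by chromatography.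

**Step 7.** Oxygen transfer may proceed stepwise with rotation, giving trans-epoxide, and the bulky diarylmethyl group may lower facial selectivity or slow the reaction on an electron-poor styrene. The fallback sets out from 11 and comes back at 13. Trans-selective semihydrogenation (H2, [Cp*RuCl(cod)]) gives the E-alkene, (E)-{3-[4-(methanesulfonyloxy)phenyl]prop-2-ene-1,1-diyl}bis[3,5-bis(benzyloxy)-2,1-phenylene] diacetate F3. Base-free asymmetric dihydroxylation (K2OsO2(OH)4, (DHQD)2PHAL, NMO, acetone–water, so that the aryl acetates survive) gives the (1R,2R)-diol, (1R,2R)-3,3-bis[2-acetoxy-4,6-bis(benzyloxy)phenyl]-1-[4-(methanesulfonyloxy)phenyl]propane-1,2-diol F4. The less hindered benzylic hydroxyl is mesylated (MsCl, collidine, −20 °C) to the monomesylate F5. DBU then closes the ring: the remaining oxygen displaces the benzylic mesylate with inversion, which turns the syn-diol of the E-alkene into the cis-epoxide 13.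

**Step 12.** The quinone methide may be consumed by self-condensation or by the electron-rich rings, and the enamine of an α-alkoxy aldehyde may react with poor face selectivity. The fallback sets out from 17 and comes back at 21; it replaces catalyst control by separation and recycling. Pyrrolidine is used as an achiral catalyst, which gives 20 together with its C3 epimer, (3S)-3,5,7-tris(benzyloxy)-8-(TU)chroman-2-ol F6. The mixture is oxidised as in step 13 and lactone 21 is separated from its epimer, (3S)-3,5,7-tris(benzyloxy)-8-(TU)chroman-2-one F7. Because C3–H of F7 is α to the lactone carbonyl, F7 is re-equilibrated with DBU and recycled.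

**Step 16.** Hydride delivery may lose face selectivity, or reduction may run through the open-chain benzylic cation, giving 2,3-trans material or over-reduction. The fallback sets out from 25 and comes back at 27. Chelation-controlled reduction with Zn(BH4)2 gives the anti carbinol, (1S,2R)-2-(benzyloxy)-1-[3,4-bis(benzyloxy)phenyl]-3-[4,6-bis(benzyloxy)-2-hydroxy-3-(TU)phenyl]propan-1-ol F8. Mitsunobu etherification (PPh3, diisopropyl azodicarboxylate, one equivalent each, 0 °C) then lets the phenol displace the activated benzylic hydroxyl with inversion, which gives the 2,3-cis ring of 27. The open-chain benzylic carbinol should be activated in preference to the C3 hydroxyl of the top unit, which is an axial ring hydroxyl between two substituted ring carbons.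

**Step 19.** The cation of 28 may be captured by nucleophilic ring positions of another molecule of 28 (oligomers) or by C6 instead of C8 of 30, and the Lewis acid may cleave the C4–aryl bond of the top unit. The fallback sets out from 28 and comes back at 31. The 2-ethoxyethyl ether is exchanged for a benzylthio group (benzyl mercaptan, BF3·OEt2, −78 °C) to give (2R,3S,4S)-3,5,7-tris(benzyloxy)-2-[3,4-bis(benzyloxy)phenyl]-4-(benzylthio)-8-(TU)chroman F9. F9 is activated with the thiophile AgBF4 at low temperature in the presence of 30, so that no strong oxophilic Lewis acid is present during the coupling.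

## Further compounds

F1 | step 9 | (2R,3R,4R)-5,7-bis(benzyloxy)-4-[2,4-bis(benzyloxy)-6-hydroxyphenyl]-2-[4-(methanesulfonyloxy)phenyl]chroman-3-ol (C4 epimer of 15, 3,4-cis) | CS(=O)(=O)Oc1ccc([C@H]2Oc3cc(OCc4ccccc4)cc(OCc4ccccc4)c3[C@@H](c3c(O)cc(OCc4ccccc4)cc3OCc3ccccc3)[C@H]2O)cc1
F2 | step 9 | (2R,3S,4S)-4-(benzylthio)-5,7-bis(benzyloxy)-2-[4-(methanesulfonyloxy)phenyl]chroman-3-ol (4β-thio, 3,4-trans) | CS(=O)(=O)Oc1ccc([C@H]2Oc3cc(OCc4ccccc4)cc(OCc4ccccc4)c3[C@H](SCc3ccccc3)[C@H]2O)cc1
F3 | step 7 | (E)-{3-[4-(methanesulfonyloxy)phenyl]prop-2-ene-1,1-diyl}bis[3,5-bis(benzyloxy)-2,1-phenylene] diacetate | CS(=O)(=O)Oc1ccc(cc1)/C=C/C(c1c(OC(C)=O)cc(OCc2ccccc2)cc1OCc1ccccc1)c1c(OC(C)=O)cc(OCc2ccccc2)cc1OCc1ccccc1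
F4 | step 7 | (1R,2R)-3,3-bis[2-acetoxy-4,6-bis(benzyloxy)phenyl]-1-[4-(methanesulfonyloxy)phenyl]propane-1,2-diol | CS(=O)(=O)Oc1ccc(cc1)[C@@H](O)[C@H](O)C(c1c(OC(C)=O)cc(OCc2ccccc2)cc1OCc1ccccc1)c1c(OC(C)=O)cc(OCc2ccccc2)cc1OCc1ccccc1
F5 | step 7 | (1R,2R)-3,3-bis[2-acetoxy-4,6-bis(benzyloxy)phenyl]-2-hydroxy-1-[4-(methanesulfonyloxy)phenyl]propyl methanesulfonate | CS(=O)(=O)Oc1ccc(cc1)[C@@H](OS(C)(=O)=O)[C@H](O)C(c1c(OC(C)=O)cc(OCc2ccccc2)cc1OCc1ccccc1)c1c(OC(C)=O)cc(OCc2ccccc2)cc1OCc1ccccc1
F6 | step 12 | (3S)-3,5,7-tris(benzyloxy)-8-(TU)chroman-2-ol (C3 epimer of 20) | CS(=O)(=O)Oc1ccc([C@H]2Oc3cc(OCc4ccccc4)cc(OCc4ccccc4)c3[C@H](c3c(OCc4ccccc4)cc(OCc4ccccc4)c4c3OC(O)[C@@H](OCc3ccccc3)C4)[C@H]2O)cc1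
F7 | step 12 | (3S)-3,5,7-tris(benzyloxy)-8-(TU)chroman-2-one (C3 epimer of 21) | CS(=O)(=O)Oc1ccc([C@H]2Oc3cc(OCc4ccccc4)cc(OCc4ccccc4)c3[C@H](c3c(OCc4ccccc4)cc(OCc4ccccc4)c4c3OC(=O)[C@@H](OCc3ccccc3)C4)[C@H]2O)cc1
F8 | step 16 | (1S,2R)-2-(benzyloxy)-1-[3,4-bis(benzyloxy)phenyl]-3-[4,6-bis(benzyloxy)-2-hydroxy-3-(TU)phenyl]propan-1-ol (anti) | CS(=O)(=O)Oc1ccc([C@H]2Oc3cc(OCc4ccccc4)cc(OCc4ccccc4)c3[C@H](c3c(O)c(C[C@@H](OCc4ccccc4)[C@@H](O)c4ccc(OCc5ccccc5)c(OCc5ccccc5)c4)c(OCc4ccccc4)cc3OCc3ccccc3)[C@H]2O)cc1
F9 | step 19 | (2R,3S,4S)-3,5,7-tris(benzyloxy)-2-[3,4-bis(benzyloxy)phenyl]-4-(benzylthio)-8-(TU)chroman (4β-thio, 3,4-trans) | CS(=O)(=O)Oc1ccc([C@H]2Oc3cc(OCc4ccccc4)cc(OCc4ccccc4)c3[C@H](c3c(OCc4ccccc4)cc(OCc4ccccc4)c4c3O[C@H](c3ccc(OCc5ccccc5)c(OCc5ccccc5)c3)[C@H](OCc3ccccc3)[C@H]4SCc3ccccc3)[C@H]2O)cc1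
A1 | alternative 1 | 4-aryl-4H-chromene (flav-2-ene) of the top unit on the benzylated lower dimer | c1ccccc1COc1ccc(cc1)C1=C[C@@H](c3c(OCc4ccccc4)cc(OCc4ccccc4)c4c3O[C@H](c3ccc(OCc5ccccc5)c(OCc5ccccc5)c3)[C@H](OCc5ccccc5)[C@H]4c3c(OCc4ccccc4)cc(OCc4ccccc4)c4c3O[C@H](c3ccc(OCc5ccccc5)c(OCc5ccccc5)c3)[C@H](OCc5ccccc5)C4)c2c(OCc6ccccc6)cc(OCc6ccccc6)cc2O1
A2 | alternative 2 | benzyl-protected trimer with free C3 hydroxyl on the top unit | c1ccccc1COc1ccc([C@H]2Oc3cc(OCc4ccccc4)cc(OCc4ccccc4)c3[C@H](c3c(OCc4ccccc4)cc(OCc4ccccc4)c4c3O[C@H](c3ccc(OCc5ccccc5)c(OCc5ccccc5)c3)[C@H](OCc5ccccc5)[C@H]4c3c(OCc4ccccc4)cc(OCc4ccccc4)c4c3O[C@H](c3ccc(OCc5ccccc5)c(OCc5ccccc5)c3)[C@H](OCc5ccccc5)C4)[C@H]2O)cc1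
A3 | alternative 3 | 3,4-trans 3-benzyloxychroman-2-ol (lactol, anomeric mixture) of the top unit on the benzylated lower dimer | OC1Oc2cc(OCc6ccccc6)cc(OCc6ccccc6)c2[C@H](c3c(OCc4ccccc4)cc(OCc4ccccc4)c4c3O[C@H](c3ccc(OCc5ccccc5)c(OCc5ccccc5)c3)[C@H](OCc5ccccc5)[C@H]4c3c(OCc4ccccc4)cc(OCc4ccccc4)c4c3O[C@H](c3ccc(OCc5ccccc5)c(OCc5ccccc5)c3)[C@H](OCc5ccccc5)C4)[C@H]1OCc6ccccc6
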